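**Retrosynthetic overview**
1. Target 15 ⇐ C40 12,12'-disulfone 14 by double loss of PhSO2H, which unveils C11=C12 and C11'=C12' (carotenoid numbering).
2. 14 ⇐ three pieces in one pot: the C10 trienyl 1,8-disulfone 11 used as a 1,8-dicarbanion (polarity reversed relative to the C10 dialdehyde and dibromide it is made from), allylated first by farnesyl bromide 12 (C11'–C12'), then by ε-C15 bromide 6 (C11–C12).
3. 6 ⇐ vinyl-α-ionol 4 ⇐ (R)-α-ionone 2 ⇐ racemic α-ionone 1 (resolution fixes C6).
4. 11 ⇐ diol 8 ⇐ C10 dialdehyde 7.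
5. No ring is built: ring A (the trimethylcyclohexene) is carried intact from α-ionone.

Assumption: the target is all-E (6R)-α-zeacarotene; racemic α-ionone 1, (2E,6E)-farnesyl bromide 12 and C10 dialdehyde 7 are taken as catalogue chemicals.

**Step 1**
Reactants: 1 racemic α-ionone
Product: 2 (R)-(+)-α-ionone
Conditions: preparative chiral SFC, amylose tris(3,5-dimethylphenylcarbamate) phase, CO2/MeOH, 35 °C; collect the dextrorotatory enantiomer
Reagents that add atoms: none
Why: Chromatographic resolution of enantiomers on a chiral stationary phase; no bond is made, and the only stereocentre of the target (C6, R) is fixed here by taking the (+)-enantiomer.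

**Step 2**
Reactants: 2 (R)-(+)-α-ionone; 3 vinylmagnesium bromide
Product: 4 (1E)-3-methyl-1-[(1R)-2,6,6-trimethylcyclohex-2-en-1-yl]penta-1,4-dien-3-ol (vinyl-α-ionol, both C3 epimers)
Conditions: vinylmagnesium bromide (1.3 equiv), THF, −10 → 20 °C; aq NH4Cl
Reagents that add atoms: vinylmagnesium bromide, C=C[Mg]Br
Why: Grignard 1,2-addition to the enone carbonyl (the vinyl-ionol reaction); the new carbinol centre forms unselectively but later becomes sp2, and C6 (γ to the carbonyl) is not enolised.

**Step 3**
Reactants: 4 vinyl-α-ionol; 5 phosphorus tribromide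
Product: 6 (2E,4E)-1-bromo-3-methyl-5-[(1R)-2,6,6-trimethylcyclohex-2-en-1-yl]penta-2,4-diene (ε-C15 bromide)
Conditions: PBr3 (0.4 equiv), pyridine (cat.), Et2O, −30 → −10 °C; cold NaHCO3 wash; used at once without purification
Reagents that add atoms: phosphorus tribromide, BrP(Br)Br
Why: Allylic bromination with transposition (SN2'/ion-pair collapse at the unhindered primary terminus) gives the conjugated primary bromide, mainly 9E; C6 lies outside the allyl system and keeps its configuration at low temperature, and the 9Z portion is corrected by the equilibration in step 6.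

**Step 4**
Reactants: 7 (2E,4E,6E)-2,7-dimethylocta-2,4,6-trienedial
Product: 8 (2E,4E,6E)-2,7-dimethylocta-2,4,6-triene-1,8-diol
Conditions: NaBH4 (1.1 equiv), THF/MeOH, 0 °C
Reagents that add atoms: none
Why: 1,2-hydride reduction of both enal carbonyls; the triene geometry is untouched and no stereocentre is formed.

**Step 5**
Reactants: 8 C10 diol; 5 phosphorus tribromide; 9 sodium benzenesulfinate
Product: 11 (2E,4E,6E)-2,7-dimethyl-1,8-bis(phenylsulfonyl)octa-2,4,6-triene, via C10 dibromide 10 (not isolated)
Conditions: PBr3 (0.8 equiv), pyridine (cat.), THF, −20 °C; then PhSO2Na (2.5 equiv), DMF, 0 → 20 °C; crystallise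
Reagents that add atoms: sodium benzenesulfinate, [Na+].[O-]S(=O)c1ccccc1; phosphorus tribromide, BrP(Br)Br (its bromine is found only in 10)
Why: Bromination of the primary allylic alcohols, then SN2 S-alkylation of the sulfinate; exchanging the leaving group for PhSO2 turns the natively electrophilic C10 termini into acidic, carbanion-forming sites, and the all-E triene is the thermodynamic isomer.

**Step 6**
Reactants: 11 C10 disulfone; 12 (2E,6E)-farnesyl bromide; 6 ε-C15 bromide
Product: 15 (6R)-α-zeacarotene [(6R)-7',8'-dihydro-ε,ψ-carotene], via C25 disulfone 13 (not isolated), via C40 disulfone 14 (not isolated)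
Conditions: n-BuLi (2.05 equiv), THF, −78 °C; 12 (1.0 equiv, slow addition), −78 °C, 20 min; 6 (1.15 equiv), −78 → −20 °C; KOMe (15 equiv), 60 °C, 3 h, Ar, dark; then heptane, reflux, crystallise
Reagents that add atoms: (2E,6E)-farnesyl bromide, CC(C)=CCC/C(C)=C/CC/C(C)=C/CBr; ε-C15 bromide 6, BrC/C=C(C)/C=C/[C@H]1C(C)=CCCC1(C)C
Why: Proposed new method: the closest known reactions are the Julia-type C-allylation of a lithiated allylic sulfone by an allylic bromide and base-induced dehydrosulfonation (vitamin A and symmetrical carotenes), but the unsymmetrical one-pot use of the dilithio C10 disulfone is new; the sulfonyl carbanions are polarity-reversed forms of the C10 termini, so each new bond (C11'–C12', then C11–C12) joins two carbons that are both natively electrophilic (allylic C–Br carbons of 12 and 6 with the C10 termini that are electrophilic in 7 and 10); the dianion should be far more nucleophilic than the mono-anion left after the first allylation, and no neutral CH2SO2Ph is present for proton-transfer scrambling, so 12 is taken up once before 6 is added; KOMe then removes two PhSO2H (1,2- and vinylogous E1cB eliminations, funnelled by prototropy to the fully conjugated octaene as thermodynamic sink); the sulfone-bearing centres of 14 are destroyed, no new stereocentre is made, C6–H is not expected to epimerise under these conditions, and Z-isomers at C9, C11 and C11' are equilibrated thermally to the all-E compound, which crystallises.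

**Compound list**
1 | racemic α-ionone, (3E)-4-(2,6,6-trimethylcyclohex-2-en-1-yl)but-3-en-2-one | CC(=O)/C=C/C1C(C)=CCCC1(C)C | starting material
2 | (R)-(+)-α-ionone | CC(=O)/C=C/[C@H]1C(C)=CCCC1(C)C | intermediate
3 | vinylmagnesium bromide | C=C[Mg]Br | starting material
4 | vinyl-α-ionol, (1E)-3-methyl-1-[(1R)-2,6,6-trimethylcyclohex-2-en-1-yl]penta-1,4-dien-3-ol, both C3 epimers | C=CC(C)(O)/C=C/[C@H]1C(C)=CCCC1(C)C | intermediate
5 | phosphorus tribromide | BrP(Br)Br | starting material
6 | ε-C15 bromide, (2E,4E)-1-bromo-3-methyl-5-[(1R)-2,6,6-trimethylcyclohex-2-en-1-yl]penta-2,4-diene | BrC/C=C(C)/C=C/[C@H]1C(C)=CCCC1(C)C | intermediate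
7 | C10 dialdehyde, (2E,4E,6E)-2,7-dimethylocta-2,4,6-trienedial | O=C/C(C)=C/C=C/C=C(C)/C=O | starting material
8 | C10 diol, (2E,4E,6E)-2,7-dimethylocta-2,4,6-triene-1,8-diol | OC/C(C)=C/C=C/C=C(C)/CO | intermediate
9 | sodium benzenesulfinate | [Na+].[O-]S(=O)c1ccccc1 | starting material
10 | C10 dibromide, (2E,4E,6E)-1,8-dibromo-2,7-dimethylocta-2,4,6-triene (not isolated) | BrC/C(C)=C/C=C/C=C(C)/CBr | intermediate
11 | C10 disulfone, (2E,4E,6E)-2,7-dimethyl-1,8-bis(phenylsulfonyl)octa-2,4,6-triene | O=S(=O)(C/C(C)=C/C=C/C=C(C)/CS(=O)(=O)c1ccccc1)c1ccccc1 | intermediate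
12 | (2E,6E)-farnesyl bromide | CC(C)=CCC/C(C)=C/CC/C(C)=C/CBr | starting material
13 | C25 disulfone, (2E,4E,6E,10E,14E)-2,7,11,15,19-pentamethyl-1,8-bis(phenylsulfonyl)icosa-2,4,6,10,14,18-hexaene, racemic at C8 (not isolated) | CC(C)=CCC/C(C)=C/CC/C(C)=C/CC(S(=O)(=O)c1ccccc1)/C(C)=C/C=C/C=C(C)/CS(=O)(=O)c1ccccc1 | intermediate
14 | C40 disulfone, (6R)-12,12'-bis(phenylsulfonyl)-11,12,11',12',7',8'-hexahydro-ε,ψ-carotene, epimers at C12 and C12' (not isolated) | CC(C)=CCC/C(C)=C/CC/C(C)=C/CC(S(=O)(=O)c1ccccc1)/C(C)=C/C=C/C=C(C)/C(S(=O)(=O)c1ccccc1)C/C=C(C)/C=C/[C@H]1C(C)=CCCC1(C)C | intermediate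
15 | (6R)-α-zeacarotene, (6R)-7',8'-dihydro-ε,ψ-carotene | CC(C)=CCC/C(C)=C/CC/C(C)=C/C=C/C(C)=C/C=C/C=C(C)/C=C/C=C(C)/C=C/[C@H]1C(C)=CCCC1(C)C | target

**Count and risks**
Total steps: 6. Longest linear sequence: 4 (steps 1, 2, 3, 6); the C10 branch is 3 (steps 4, 5, 6).

Most likely to fail, first: step 6. The first allylation may not stop cleanly at mono-alkylation. The mono-anion of 13 can lose sulfinate through the triene before it meets 6. Symmetrical carotenes (from double farnesylation or double ε-allylation) would have to be removed on MgO. The fallback swaps the polarity of the partners so that the C10 unit is the electrophile and no trienyl disulfone anion is needed. It sets out from 4, 12 and crude dibromide 10 and comes back at 15. Alcohol 4 with PhSO2Na in AcOH gives the ε-C15 sulfone F1 (crystalline, 9E). Bromide 12 with PhSO2Na in DMF gives farnesyl phenyl sulfone F2. Lithiated F2 (n-BuLi, THF, −78 °C) is added to a threefold excess of 10 to give the isolated C25 bromo sulfone F3. Lithiated F1 alkylates F3 to the C40 11,11'-disulfone F4, and KOMe eliminates both sulfinates to 15.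

Second: step 3. Bromide 6 is labile, carries some 9Z isomer, and can ionise with loss of the C6 proton. The fallback generates the ε-C15 electrophile catalytically instead. It sets out from 4 and comes back at 14. Deprotonation of 4 (n-BuLi) and ClCO2Me gives the tertiary allylic methyl carbonate F5, which can be stored. With Pd(PPh3)4 (zerovalent palladium, 3 mol %) in THF at 0 °C it forms a pentadienylpalladium cation. The sulfonyl carbanion of 13 attacks this at the unhindered terminal carbon (Tsuji–Trost allylation) to give 14 with 9E geometry, which is eliminated as in step 6.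

Third: step 5. Dibromide 10 may decompose or give rearranged sulfones. The fallback goes through a palladium π-allyl instead of SN2. It sets out from 8 and comes back at 11. Acetylation (Ac2O, pyridine) gives the diacetate F6. Pd(PPh3)4 (zerovalent palladium) with PhSO2Na in THF/MeOH then gives the linear disulfone 11 under thermodynamic control (reversible allylic sulfonylation).

**Further compounds**
F1 | step 6 | ε-C15 sulfone, (2E,4E)-3-methyl-5-[(1R)-2,6,6-trimethylcyclohex-2-en-1-yl]penta-2,4-dienyl phenyl sulfone | O=S(=O)(C/C=C(C)/C=C/[C@H]1C(C)=CCCC1(C)C)c1ccccc1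
F2 | step 6 | (2E,6E)-farnesyl phenyl sulfone | CC(C)=CCC/C(C)=C/CC/C(C)=C/CS(=O)(=O)c1ccccc1
F3 | step 6 | C25 bromo sulfone, (2E,4E,6E,10E,14E)-1-bromo-2,7,11,15,19-pentamethyl-9-(phenylsulfonyl)icosa-2,4,6,10,14,18-hexaene, racemic | CC(C)=CCC/C(C)=C/CC/C(C)=C/C(S(=O)(=O)c1ccccc1)C/C(C)=C/C=C/C=C(C)/CBr
F4 | step 6 | C40 11,11'-disulfone, (6R)-11,11'-bis(phenylsulfonyl)-11,12,11',12',7',8'-hexahydro-ε,ψ-carotene, epimers at C11 and C11' | CC(C)=CCC/C(C)=C/CC/C(C)=C/C(S(=O)(=O)c1ccccc1)C/C(C)=C/C=C/C=C(C)/CC(S(=O)(=O)c1ccccc1)/C=C(C)/C=C/[C@H]1C(C)=CCCC1(C)C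
F5 | step 3 | methyl carbonate of vinyl-α-ionol, methyl (1E)-3-methyl-1-[(1R)-2,6,6-trimethylcyclohex-2-en-1-yl]penta-1,4-dien-3-yl carbonate | COC(=O)OC(C)(C=C)/C=C/[C@H]1C(C)=CCCC1(C)C
F6 | step 5 | C10 diacetate, (2E,4E,6E)-2,7-dimethylocta-2,4,6-triene-1,8-diyl diacetate | CC(=O)OC/C(C)=C/C=C/C=C(C)/COC(C)=O
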